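## Structural features

The target has one ring, a 1,4-benzoquinone (ring A). It carries a methyl group at C6 and, at C2, an unbranched sixteen-carbon chain joined through the benzylic and allylic methylene C1'; C1 is the carbonyl between the two substituted ring carbons. The chain holds three trisubstituted E olefins (C2'=C3', C6'=C7', C10'=C11') separated by two-carbon bridges and ends in an isopropylidene group (C14'=C15'). C3' and C7' carry methyl groups, whereas C11' carries CH2OH. The only stereocentre is C12' (R), a secondary carbinol allylic to C10'=C11' and homoallylic to C14'=C15'; it has no neighbouring stereocentre but sits directly on the one olefin whose geometry is hard to control. Fragile elements are the quinone (bases, nucleophiles, peroxide, light, cyclisation onto C2'=C3' to a chromenol), the doubly activated C1' methylene, the skipped polyene (acid-induced cyclisation) and the 2-alkylidene-1,3-diol (allylic ionisation, over-oxidation). The real difficulty is C10'=C11': C11' bears two oxygenated carbons of almost equal size, CH2OH and C12'H(OH), so neither thermodynamics nor carbonyl olefination tells the two geometries apart. The key step uses the fact that O12' is propargylic to a C10'≡C11' alkyne retron: an alkoxide on C12' holds magnesium on C10' in a five-membered chelate (O12', C12', C11', C10', Mg) while a hydroxymethyl synthon adds to C11' from the opposite side, which places the new carbon cis to C9'.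

## Logic of the disconnections

26 to 25: the two carbonyl groups of ring A (C1, C4) are taken back to aryl methyl ethers. A quinone would not survive organolithium, Grignard or peroxide reagents, whereas 25 tolerates all of them. The forward oxidation must be faster on the arene than on the 1,3-diol and the olefins, and it must avoid base.

25 to 24: the C–O bond of the primary hydroxyl on the C11' branch is exchanged for a C–Si bond. The hydroxymethyl carbon thereby becomes a carbon nucleophile, and O12' is left as the only free hydroxyl and the only directing group. The forward oxidation must keep the position and geometry of C10'=C11' and must not be acidic, because 24 is an allylsilane.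

24 to 19 and 21: the C11'–CH2 bond is cut and the C10' hydrogen removed, which reveals the C10'≡C11' alkyne. This removes the difficult olefin and the branch in one operation and leaves a linear chain whose only stereocentre is a propargylic carbinol. The forward step must add carbon to C11' and metal to C10' in anti fashion on a slow substrate class, and the free hydroxyl consumes one equivalent of 21.

21 to 20: the C–Mg bond is traced to a C–Cl bond. The demand is only that the reagent does not attack its own Si–O bond.

19 to 18: the C12'–H bond is cut, so the stereocentre arises by reduction of a prochiral ketone. The catalyst has to distinguish an alkynyl from a primary alkyl flank, a well-differentiated pair. The conditions must be free of base because C13' is doubly activated.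

18 to 13 and 16, then 16 to 14: the C11'–C12' bond is cut as an acyl substitution. 13, the advanced fragment, can be the limiting component, which aldehyde alkynylations that need excess alkyne do not allow. Addition must outrun α-deprotonation of 16, and the quench must be cold and acidic. 16 comes from 14 by cutting the amide C–N bond.

13 to 9 and 10: the C8'–C9' bond is cut, and 10 supplies C9', C10' and C11' as one three-carbon unit. The nucleophile must react at its propargylic terminus and by SN2 at the allylic bromide. The silyl group is removed in the same flask (through 12).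

9 to 8 to 7: C8'–Br is traced to C8'–O and then to C8'–H. This single C–H oxidation is what lets a purchased geranyl unit supply both internal E olefins. It must select the methyl group trans to C5' on the terminal olefin over the second olefin and the C1' methylene.

7 to 3 and 4: the bond between ring A and C1' is cut, giving 3 (used as 5 and 6) and 4. The chain is reduced to a ten-carbon unit with both olefins in place. The arylmetal must attack the primary allylic carbon without transposition.

3 to 2 to 1: an O–CH3 bond and then the C–Br bond are cut. 1 already carries both oxygens and the methyl group, so only one substituent has to be introduced, ortho to the free hydroxyl.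

## Other disconnections considered

Alternative 1: The cut runs through ring A. Bonds C3–C4, C1–C2 and C1–C6 are disconnected, which leads to the chromium alkenylcarbene complex A2 and the terminal 1,4-enyne A3 that carries the whole side chain as its bis-silyl ether; C1 comes from a carbonyl ligand of A2.
- Forward key step: A2 and A3 are warmed in an ether solvent. Alkyne insertion, CO insertion to a vinylketene and 6π-electrocyclisation close the six-membered ring and give the 4-methoxyphenol A1.
- In its favour: the substitution pattern of ring A follows from the mechanism, and the route is convergent. On ring regiochemistry it is the equal of the chosen plan. On the final oxidation it is better, because the free phenol of A1 is oxidised to the quinone more easily than a dimethyl ether.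
- Against it here: the ring is the easy part of the molecule. A3 must already contain C10'=C11' and C12', so the real problem is only moved into the synthesis of A3. Both hydroxyls need protection and release, the skipped enyne terminus is prone to base-induced isomerisation, the remote olefins may intercept carbene or ketene intermediates, and chromium is stoichiometric.
- Comparison: the annulation creates no stereo-element, whereas step 11 creates the one that matters. In step count it should be longer by the protecting-group steps, the preparation of A2 and the installation of the propargyl terminus.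

Alternative 2: The cut removes the C3' methyl group and the C1'–C2' bond, so the chain ends in the terminal alkyne A5 (C2'H≡C3') and the arene arrives as the benzyl chloride A6.
- Forward key step: A5 undergoes zirconium-catalysed syn-methylalumination, methyl to C3' and aluminium to C2'. The alkenylalane is coupled in the same pot with A6 under nickel catalysis to give A4.
- In its favour: this carbometalation is among the most reliable routes to an E trisubstituted olefin, and there is no SN2 against SN2' question as in step 3. The arene enters late, so no oxidation has to be run in its presence, which is an advantage over step 4. On the geometry of C2'=C3' it is the equal of the chosen plan, and on convergence it is better.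
- Against it here: C2'=C3' is no problem when it is bought with a geranyl unit. A5 has to be built without that unit, so C6'=C7' needs its own olefin synthesis. A5 must again contain C10'=C11' and C12', which this step does not address. A Lewis-acidic alane in excess meets the allylic silyl ether at C12', and two silyl groups go on and come off.
- Comparison: both plans set olefin geometry by alkyne carbometalation, syn and unassisted in one case, anti and chelate-controlled in the other. Only the chosen plan applies it to the olefin that is hard to make. The step count should be clearly higher.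

Alternative 3: The cut is C12'–C13'. The prenyl group is removed and C12' becomes the formyl carbon of the E enal A8, whose primary hydroxyl is silylated.
- Forward key step: A8 and the carbinol A9 (whichever enantiomer gives 12'R) are treated with a catalytic sulfonic acid. Hemiacetal formation, ionisation to an oxocarbenium ion and a [3,3]-sigmatropic shift through a chair form C12'–C13', move the double bond to C14'=C15', release the ketone A10 and give A7.
- In its favour: the prenyl group is transferred in its linear form without a metal, and the stereocentre comes from an inexpensive auxiliary. No β,γ-unsaturated carbonyl compound such as 16 or 18 has to be handled, a point on which it is better than the chosen plan. In expected enantiocontrol at C12' the two plans are about equal.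
- Against it here: the step does not set C10'=C11'. That geometry must be built into A8, where C11' carries a formyl and a silyloxymethyl group that differ only in oxidation state, so two nearly equivalent hydroxymethyl groups would first have to be told apart. Conjugated aldehydes are the less reactive acceptors in this transfer. The acid, the oxocarbenium ion and the allylic cation that A7 can form all endanger the skipped polyene, the silyl ether and the electron-rich arene.
- Comparison: in the chosen plan the order is reversed, C12' is set first and then dictates the olefin geometry, so the two oxygenated carbons on C11' are differentiated automatically. The route is estimated to be two to three steps longer and needs one protecting group on the chain where the chosen plan needs none.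

Key step: step 11

## Remarks

- Chain atoms are numbered C1' to C16' from the ring-bound methylene; ring A is numbered with C1 as the carbonyl between the chain-bearing C2 and the methyl-bearing C6.
- Allylsilane 24 is 10'Z by the sequence rule because silicon outranks oxygen on the C11' branch; its spatial arrangement is that of the 10'E olefin of 25 and 26, and no isomerisation is implied.
- A bromocresol without a para oxygen would need an extra ring oxidation; phenol 1 already holds that oxygen, so the aryl bromide 3 is reached in two steps.
- Assumption: 1, 4, 10, 14 and 20 are purchased; 4 is passed through a short plug of basic alumina before use.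
- Assumption: the sense of induction in step 9 is taken from the behaviour of this catalyst family with alkynyl ketones and would be confirmed by Mosher ester analysis of 19.

## Route

Step 1
Reactants: 1 4-methoxy-2-methylphenol
Product: 2 2-bromo-4-methoxy-6-methylphenol
Conditions: NBS, i-Pr2NH (0.1 equiv), CH2Cl2, 0 °C
Reagents that add atoms: N-bromosuccinimide, O=C1CCC(=O)N1Br
Why: Electrophilic aromatic bromination; the free hydroxyl is the strongest donor and its para position is blocked by methoxy, so the N-bromoamine formed from NBS and the amine should deliver bromine to C6, the only open position ortho to OH.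

Step 2
Reactants: 2 2-bromo-4-methoxy-6-methylphenol
Product: 3 1-bromo-2,5-dimethoxy-3-methylbenzene
Conditions: MeI, K2CO3, acetone, reflux
Reagents that add atoms: iodomethane, CI
Why: Williamson ether synthesis on the phenoxide; the flanking bromine and methyl groups do not stop methylation by the small electrophile.

Step 3
Reactants: 3 1-bromo-2,5-dimethoxy-3-methylbenzene; 4 geranyl bromide [(2E)-1-bromo-3,7-dimethylocta-2,6-diene]
Product: 7 1-[(2E)-3,7-dimethylocta-2,6-dien-1-yl]-2,5-dimethoxy-3-methylbenzene, via aryllithium 5 (not isolated), via arylcopper 6 (not isolated)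
Conditions: n-BuLi, THF, −78 °C; CuBr·SMe2, −78 to −40 °C; 4, −78 to 0 °C
Reagents that add atoms: none
Why: Bromine–lithium exchange, transmetalation to an arylcopper (monovalent copper) and SN2 allylation; the arylcopper should attack the primary carbon of 4 and not the fully substituted γ-carbon, so the E-geranyl unit is transferred unchanged and C2'=C3' and C6'=C7' are installed together.

Step 4
Reactants: 7 1-[(2E)-3,7-dimethylocta-2,6-dien-1-yl]-2,5-dimethoxy-3-methylbenzene
Product: 8 (2E,6E)-8-(2,5-dimethoxy-3-methylphenyl)-2,6-dimethylocta-2,6-dien-1-ol
Conditions: SeO2 (0.3 equiv), t-BuOOH, salicylic acid (0.1 equiv), CH2Cl2, 0 °C to rt, stopped at partial conversion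
Reagents that add atoms: selenium dioxide, O=[Se]=O; tert-butyl hydroperoxide, CC(C)(C)OO
Why: Riley allylic oxidation (ene reaction, then [2,3]-sigmatropic shift) run with catalytic SeO2 and t-BuOOH as terminal oxidant; the terminal isopropylidene olefin is the most accessible and its methyl group trans to C5' is oxidised, which gives the E allylic alcohol, and early interruption allows 7 to be recycled and limits enal formation.

Step 5
Reactants: 8 (2E,6E)-8-(2,5-dimethoxy-3-methylphenyl)-2,6-dimethylocta-2,6-dien-1-ol
Product: 9 1-[(2E,6E)-8-bromo-3,7-dimethylocta-2,6-dien-1-yl]-2,5-dimethoxy-3-methylbenzene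
Conditions: CBr4, PPh3, CH2Cl2, 0 °C
Reagents that add atoms: carbon tetrabromide, BrC(Br)(Br)Br
Why: Appel reaction; the primary allylic alcohol is converted into the bromide under neutral conditions by SN2 displacement of the oxyphosphonium ion, without allylic transposition and without harm to the electron-rich arene.

Step 6
Reactants: 9 1-[(2E,6E)-8-bromo-3,7-dimethylocta-2,6-dien-1-yl]-2,5-dimethoxy-3-methylbenzene; 10 trimethyl(prop-1-yn-1-yl)silane
Product: 13 1-[(2E,6E)-3,7-dimethylundeca-2,6-dien-10-yn-1-yl]-2,5-dimethoxy-3-methylbenzene, via lithiopropyne 11 (not isolated), via silylalkyne 12 (not isolated)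
Conditions: 10, n-BuLi, THF, −78 to −30 °C; 9, −78 °C to rt; then MeOH, K2CO3, rt
Reagents that add atoms: none
Why: Propargylic lithiation of 10 and SN2 alkylation by the primary allylic bromide form C8'–C9'; the silyl group steers the ambident propargyl–allenyl anion to react at its CH2 terminus, and methoxide then cleaves the C(sp)–Si bond in the same flask.

Step 7
Reactants: 14 4-methylpent-3-enoic acid
Product: 16 N-methoxy-N,4-dimethylpent-3-enamide, via acylimidazole 15 (not isolated)
Conditions: CDI, CH2Cl2, rt; MeNH(OMe)·HCl, rt
Reagents that add atoms: N,O-dimethylhydroxylamine hydrochloride, CNOC.Cl; 1,1'-carbonyldiimidazole, O=C(n1ccnc1)n1ccnc1 (imidazolyl group of 15 only)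
Why: Amide formation through the acylimidazole; the activation is neutral, which avoids the double-bond migration that an acid chloride with amine base could cause.

Step 8
Reactants: 13 1-[(2E,6E)-3,7-dimethylundeca-2,6-dien-10-yn-1-yl]-2,5-dimethoxy-3-methylbenzene; 16 N-methoxy-N,4-dimethylpent-3-enamide
Product: 18 (10E,14E)-16-(2,5-dimethoxy-3-methylphenyl)-2,10,14-trimethylhexadeca-2,10,14-trien-6-yn-5-one, via lithium acetylide 17 (not isolated)
Conditions: 13, n-BuLi, THF, −78 °C; 16 (1.2 equiv), −78 to −20 °C; inverse quench into cold 1 M HCl
Reagents that add atoms: none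
Why: Weinreb ketone synthesis; the acetylide adds to the amide to give a chelated tetrahedral adduct that collapses only at the quench, so there is no over-addition, and the cold acidic quench protonates the liberated N,O-dimethylhydroxylamine before it can add to the ynone or shift the skipped olefin.

Step 9
Reactants: 18 (10E,14E)-16-(2,5-dimethoxy-3-methylphenyl)-2,10,14-trimethylhexadeca-2,10,14-trien-6-yn-5-one
Product: 19 (5R,10E,14E)-16-(2,5-dimethoxy-3-methylphenyl)-2,10,14-trimethylhexadeca-2,10,14-trien-6-yn-5-ol
Conditions: Ru[(R,R)-TsNCH(Ph)CH(Ph)NH](p-cymene) (3 mol %), i-PrOH, rt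
Reagents that add atoms: none
Why: Noyori asymmetric transfer hydrogenation of an alkynyl ketone with the preformed 16-electron amido complex, without added base; hydride and proton pass through the six-membered metal–ligand bifunctional transition state, and the (R,R)-diamine is expected to give the R carbinol because the alkynyl group takes the place that aryl holds in aryl ketone reduction, so C12' is set here under catalyst control.

Step 10
Reactants: 20 (chloromethyl)dimethyl(propan-2-yloxy)silane
Product: 21 chloro{[dimethyl(propan-2-yloxy)silyl]methyl}magnesium
Conditions: Mg turnings, BrCH2CH2Br (cat.), THF, reflux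
Reagents that add atoms: magnesium, [Mg]
Why: Grignard formation from a primary chloromethylsilane; the bulky isopropoxy group shields silicon against attack by the reagent, so the solution can be titrated and stored briefly.

Step 11
Reactants: 19 (5R,10E,14E)-16-(2,5-dimethoxy-3-methylphenyl)-2,10,14-trimethylhexadeca-2,10,14-trien-6-yn-5-ol; 21 chloro{[dimethyl(propan-2-yloxy)silyl]methyl}magnesium
Product: 24 (5R,6Z,10E,14E)-16-(2,5-dimethoxy-3-methylphenyl)-6-{[dimethyl(propan-2-yloxy)silyl]methyl}-2,10,14-trimethylhexadeca-2,6,10,14-tetraen-5-ol, via magnesium alkoxide 22 (not isolated), via oxamagnesacycle 23 (not isolated)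
Conditions: 21 (4 equiv), CuI (0.2 equiv), THF/toluene, 0 to 50 °C; aq. NH4Cl/NH3, 0 °C
Reagents that add atoms: none
Why: The first equivalent of 21 deprotonates O12'–H to the alkoxide, CuI and further 21 form a silylmethylcopper species that activates the alkyne, and the silylmethyl carbon bonds to C11' while magnesium bonds to C10' on the side of O12', which gives the five-membered oxamagnesacycle (O12', C12', C11', C10', Mg). The closest known reaction type is the copper-catalysed anti-carbomagnesiation of propargylic alkoxides by Grignard reagents, silylmethyl reagents included. No ring of the product is closed; the only ring is the transient chelate, formed by a five-membered closure and opened again on protonolysis. No new stereocentre is formed and C12' cannot epimerise as its alkoxide; the new stereo-element is the C10'=C11' geometry, which the chelate controls. The step needs regioselectivity (carbon to C11', metal to C10') and anti addition, and both follow from the chelate, because O12' can hold a C10'–Mg bond only if that bond is cis to C12', which leaves the silylmethyl group cis to C9'. Protonolysis of C10'–Mg by buffered NH4Cl proceeds with retention and gives the olefin that is Z by the sequence rule yet has the spatial arrangement required for the 10'E diol. An internal alkyl-substituted alkyne reacts slowly, hence the excess of 21, the raised CuI loading and gentle warming, while the aryl ethers and the trisubstituted olefins are inert to the reagent.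

Step 12
Reactants: 24 (5R,6Z,10E,14E)-16-(2,5-dimethoxy-3-methylphenyl)-6-{[dimethyl(propan-2-yloxy)silyl]methyl}-2,10,14-trimethylhexadeca-2,6,10,14-tetraen-5-ol
Product: 25 (5R,6E,10E,14E)-16-(2,5-dimethoxy-3-methylphenyl)-6-(hydroxymethyl)-2,10,14-trimethylhexadeca-2,6,10,14-tetraen-5-ol
Conditions: 30% H2O2, KF, KHCO3, THF/MeOH (1:1), rt
Reagents that add atoms: hydrogen peroxide, OO
Why: Tamao oxidation; fluoride and hydrogen carbonate activate the alkoxysilane towards hydroperoxide and the allylic CH2 migrates from silicon to oxygen, so C–Si becomes C–OH without allylic transposition, and the olefins are not epoxidised by basic H2O2 when no nitrile is present.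

Step 13
Reactants: 25 (5R,6E,10E,14E)-16-(2,5-dimethoxy-3-methylphenyl)-6-(hydroxymethyl)-2,10,14-trimethylhexadeca-2,6,10,14-tetraen-5-ol
Product: 26 2-[(2E,6E,10E,12R)-12-hydroxy-11-(hydroxymethyl)-3,7,15-trimethylhexadeca-2,6,10,14-tetraen-1-yl]-6-methylcyclohexa-2,5-diene-1,4-dione
Conditions: (NH4)2Ce(NO3)6 (2.5 equiv), MeCN/H2O (2:1), 0 °C, 15 min
Reagents that add atoms: water, O
Why: Oxidative demethylation of the 1,4-dimethoxyarene by two single-electron oxidations with tetravalent cerium; water attacks the arene radical cation at the methoxy-bearing carbons and methanol is lost, which should give the quinone within minutes at 0 °C, before the allylic diol or the olefins react.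

## Compound list

1 | 4-methoxy-2-methylphenol | Cc1cc(OC)ccc1O | starting material
2 | 2-bromo-4-methoxy-6-methylphenol | Cc1cc(OC)cc(Br)c1O | intermediate
3 | 1-bromo-2,5-dimethoxy-3-methylbenzene | COc1cc(C)c(OC)c(Br)c1 | intermediate
4 | geranyl bromide, (2E)-1-bromo-3,7-dimethylocta-2,6-diene | CC(C)=CCC/C(C)=C/CBr | starting material
5 | (2,5-dimethoxy-3-methylphenyl)lithium, formed in the flask | [Li]c1cc(OC)cc(C)c1OC | intermediate
6 | (2,5-dimethoxy-3-methylphenyl)copper, formed in the flask | [Cu]c1cc(OC)cc(C)c1OC | intermediate
7 | 1-[(2E)-3,7-dimethylocta-2,6-dien-1-yl]-2,5-dimethoxy-3-methylbenzene | CC(C)=CCC/C(C)=C/Cc1cc(OC)cc(C)c1OC | intermediate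
8 | (2E,6E)-8-(2,5-dimethoxy-3-methylphenyl)-2,6-dimethylocta-2,6-dien-1-ol | OC/C(C)=C/CC/C(C)=C/Cc1cc(OC)cc(C)c1OC | intermediate
9 | 1-[(2E,6E)-8-bromo-3,7-dimethylocta-2,6-dien-1-yl]-2,5-dimethoxy-3-methylbenzene | BrC/C(C)=C/CC/C(C)=C/Cc1cc(OC)cc(C)c1OC | intermediate
10 | trimethyl(prop-1-yn-1-yl)silane | CC#C[Si](C)(C)C | starting material
11 | [3-(trimethylsilyl)prop-2-yn-1-yl]lithium, formed in the flask | [Li]CC#C[Si](C)(C)C | intermediate
12 | [(5E,9E)-11-(2,5-dimethoxy-3-methylphenyl)-5,9-dimethylundeca-5,9-dien-1-yn-1-yl]trimethylsilane, formed in the flask | C[Si](C)(C)C#CCC/C(C)=C/CC/C(C)=C/Cc1cc(OC)cc(C)c1OC | intermediate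
13 | 1-[(2E,6E)-3,7-dimethylundeca-2,6-dien-10-yn-1-yl]-2,5-dimethoxy-3-methylbenzene | C#CCC/C(C)=C/CC/C(C)=C/Cc1cc(OC)cc(C)c1OC | intermediate
14 | 4-methylpent-3-enoic acid | CC(C)=CCC(=O)O | starting material
15 | 1-(4-methylpent-3-enoyl)imidazole, formed in the flask | CC(C)=CCC(=O)n1ccnc1 | intermediate
16 | N-methoxy-N,4-dimethylpent-3-enamide | CC(C)=CCC(=O)N(C)OC | intermediate
17 | lithium acetylide of 13, formed in the flask | [Li]C#CCC/C(C)=C/CC/C(C)=C/Cc1cc(OC)cc(C)c1OC | intermediate
18 | (10E,14E)-16-(2,5-dimethoxy-3-methylphenyl)-2,10,14-trimethylhexadeca-2,10,14-trien-6-yn-5-one | CC(C)=CCC(=O)C#CCC/C(C)=C/CC/C(C)=C/Cc1cc(OC)cc(C)c1OC | intermediate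
19 | (5R,10E,14E)-16-(2,5-dimethoxy-3-methylphenyl)-2,10,14-trimethylhexadeca-2,10,14-trien-6-yn-5-ol (C5 is C12') | CC(C)=CC[C@@H](O)C#CCC/C(C)=C/CC/C(C)=C/Cc1cc(OC)cc(C)c1OC | intermediate
20 | (chloromethyl)dimethyl(propan-2-yloxy)silane | CC(C)O[Si](C)(C)CCl | starting material
21 | chloro{[dimethyl(propan-2-yloxy)silyl]methyl}magnesium | CC(C)O[Si](C)(C)C[Mg]Cl | intermediate
22 | chloromagnesium alkoxide of 19 (12'R), formed in the flask | CC(C)=CC[C@@H](O[Mg]Cl)C#CCC/C(C)=C/CC/C(C)=C/Cc1cc(OC)cc(C)c1OC | intermediate
23 | five-membered oxamagnesacycle O12'–Mg–C10'=C11'–C12' (12'R) with the silylmethyl group on C11' and the chain on C10', formed in the flask | CC(C)=CC[C@H]1O[Mg]C(CC/C(C)=C/CC/C(C)=C/Cc2cc(OC)cc(C)c2OC)=C1C[Si](C)(C)OC(C)C | intermediate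
24 | (5R,6Z,10E,14E)-16-(2,5-dimethoxy-3-methylphenyl)-6-{[dimethyl(propan-2-yloxy)silyl]methyl}-2,10,14-trimethylhexadeca-2,6,10,14-tetraen-5-ol | CC(C)=CC[C@@H](O)/C(=C/CC/C(C)=C/CC/C(C)=C/Cc1cc(OC)cc(C)c1OC)C[Si](C)(C)OC(C)C | intermediate
25 | (5R,6E,10E,14E)-16-(2,5-dimethoxy-3-methylphenyl)-6-(hydroxymethyl)-2,10,14-trimethylhexadeca-2,6,10,14-tetraen-5-ol | CC(C)=CC[C@@H](O)/C(=C/CC/C(C)=C/CC/C(C)=C/Cc1cc(OC)cc(C)c1OC)CO | intermediate
26 | 2-[(2E,6E,10E,12R)-12-hydroxy-11-(hydroxymethyl)-3,7,15-trimethylhexadeca-2,6,10,14-tetraen-1-yl]-6-methylcyclohexa-2,5-diene-1,4-dione | CC(C)=CC[C@@H](O)/C(=C/CC/C(C)=C/CC/C(C)=C/CC1=CC(=O)C=C(C)C1=O)CO | target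

## Step count and weak points

Total step count: 13. Longest linear sequence: 11 steps (steps 1 to 6, 8, 9, 11, 12 and 13); steps 7 and 10 are side branches.

Step 11 (key step).
- What may go wrong: carbometalation of the alkyl-substituted internal alkyne may stall, and the alkoxysilyl Grignard reagent may decay at the temperature needed. Anti selectivity may be lost through an unchelated syn-carbocupration if the copper loading is raised too far. The allylsilane may be protodesilylated if the quench turns acidic.
- Fallback: it sets out from 19 and forms the C11'–CH2 bond by cross-coupling, the geometry coming from a trans-hydrometalation. Hydroxyl-directed trans-hydrostannation of 19 with Bu3SnH and catalytic [Cp*RuCl]4 in CH2Cl2 should place tin on C11' and hydrogen on C10' in anti fashion and give the (Z)-α-stannyl allylic alcohol F1. Iododestannylation with I2 in CH2Cl2 at −78 °C with retention gives the alkenyl iodide F2. Kumada coupling of F2 with 21 (3 equiv) and Pd(PPh3)4 (zerovalent palladium) in THF returns to the route at 24.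

Step 4.
- What may go wrong: site selectivity may be poor among the terminal methyl group, the allylic positions of the C2'=C3' olefin and the doubly activated C1' methylene. Over-oxidation to the enal may also occur; that part is reversible by treating the crude product with NaBH4.
- Fallback: the oxidation is done before the arene is attached. It sets out from 3 (as arylcopper 6) and commercial geranyl acetate and comes back at 8. Geranyl acetate is oxidised with catalytic SeO2 and t-BuOOH, for which the deactivated internal olefin ensures terminal selectivity, to the hydroxy acetate F3. Silylation with TBSCl and imidazole gives F4, methanolysis of the acetate with K2CO3 in MeOH gives the allylic alcohol F5, and CBr4 with PPh3 gives the bromide F6. Coupling of F6 with 6 as in step 3 gives the silyl ether F7, and Bu4NF in THF releases 8.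

Step 8.
- What may go wrong: the acetylide may deprotonate the α-position of 16 and not add, the liberated hydroxylamine may add to the ynone in conjugate fashion, and the β,γ-double bond may migrate during work-up.
- Fallback: it sets out from 13 (as 17) and returns at 18. The acetylide 17 is added at −78 °C to 4-methylpent-3-enal F8, made by Dess–Martin oxidation of commercial 4-methylpent-3-en-1-ol and used as a cold solution. The racemic propargylic alcohol F9 is then oxidised with MnO2 in CH2Cl2 under neutral conditions to 18.

Step 9.
- What may go wrong: the basic amido complex may move the skipped C14'=C15' olefin into conjugation before hydride transfer, and enantiomeric purity may erode if the reduction becomes reversible at long reaction times.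
- Fallback: the stereocentre and the C11'–C12' bond are made together, bypassing 18. It sets out from 13 and returns at 19. 13 is converted with ZnMe2 into the alkynylzinc and added to aldehyde F8 (prepared as in the fallback to step 8, used in excess) in toluene with a ProPhenol ligand and Ph3PO. The ligand antipode is chosen for delivery to the Si face of the aldehyde, and the sense is checked by Mosher ester analysis on the first batch.

Step 13.
- What may go wrong: the acidic tetravalent cerium medium may ionise or oxidise the allylic 1,3-diol or attack the trisubstituted olefins, and the product may cyclise to a chromenol during isolation.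
- Fallback: it sets out from 25 and ends at 26. Anodic oxidation of 25 in methanolic KOH (Pt anode, constant current) should give the quinone bis(dimethyl ketal) F10 without a chemical oxidant. Dilute aqueous oxalic acid in acetone then hydrolyses F10 to 26.

## Further compounds

F1 | step 11 | (5R,6Z,10E,14E)-16-(2,5-dimethoxy-3-methylphenyl)-2,10,14-trimethyl-6-(tributylstannyl)hexadeca-2,6,10,14-tetraen-5-ol | CC(C)=CC[C@@H](O)/C(=C/CC/C(C)=C/CC/C(C)=C/Cc1cc(OC)cc(C)c1OC)[Sn](CCCC)(CCCC)CCCC
F2 | step 11 | (5R,6Z,10E,14E)-16-(2,5-dimethoxy-3-methylphenyl)-6-iodo-2,10,14-trimethylhexadeca-2,6,10,14-tetraen-5-ol | CC(C)=CC[C@@H](O)/C(=C/CC/C(C)=C/CC/C(C)=C/Cc1cc(OC)cc(C)c1OC)I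
F3 | step 4 | (2E,6E)-8-hydroxy-3,7-dimethylocta-2,6-dien-1-yl acetate | OC/C(C)=C/CC/C(C)=C/COC(C)=O
F4 | step 4 | (2E,6E)-8-[tert-butyl(dimethyl)silyl]oxy-3,7-dimethylocta-2,6-dien-1-yl acetate | CC(C)(C)[Si](C)(C)OC/C(C)=C/CC/C(C)=C/COC(C)=O
F5 | step 4 | (2E,6E)-8-[tert-butyl(dimethyl)silyl]oxy-3,7-dimethylocta-2,6-dien-1-ol | CC(C)(C)[Si](C)(C)OC/C(C)=C/CC/C(C)=C/CO
F6 | step 4 | [(2E,6E)-8-bromo-2,6-dimethylocta-2,6-dien-1-yl]oxy(tert-butyl)dimethylsilane | CC(C)(C)[Si](C)(C)OC/C(C)=C/CC/C(C)=C/CBr
F7 | step 4 | tert-butyl{[(2E,6E)-8-(2,5-dimethoxy-3-methylphenyl)-2,6-dimethylocta-2,6-dien-1-yl]oxy}dimethylsilane | CC(C)(C)[Si](C)(C)OC/C(C)=C/CC/C(C)=C/Cc1cc(OC)cc(C)c1OC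
F8 | step 8 | 4-methylpent-3-enal | CC(C)=CCC=O
F9 | step 8 | racemic (10E,14E)-16-(2,5-dimethoxy-3-methylphenyl)-2,10,14-trimethylhexadeca-2,10,14-trien-6-yn-5-ol | CC(C)=CCC(O)C#CCC/C(C)=C/CC/C(C)=C/Cc1cc(OC)cc(C)c1OC
F0 | step 9 | none | none
F10 | step 13 | (5R,6E,10E,14E)-6-(hydroxymethyl)-2,10,14-trimethyl-16-(3,3,6,6-tetramethoxy-5-methylcyclohexa-1,4-dien-1-yl)hexadeca-2,6,10,14-tetraen-5-ol | CC(C)=CC[C@@H](O)/C(=C/CC/C(C)=C/CC/C(C)=C/CC1=CC(OC)(OC)C=C(C)C1(OC)OC)CO
A1 | alternative 1 | 2-[(2E,6E,10E,12R)-12-[tert-butyl(dimethyl)silyl]oxy-11-({[tert-butyl(dimethyl)silyl]oxy}methyl)-3,7,15-trimethylhexadeca-2,6,10,14-tetraen-1-yl]-4-methoxy-6-methylphenol | CC(C)=CC[C@@H](O[Si](C)(C)C(C)(C)C)/C(=C/CC/C(C)=C/CC/C(C)=C/Cc1cc(OC)cc(C)c1O)CO[Si](C)(C)C(C)(C)C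
A2 | alternative 1 | pentacarbonyl[(2E)-1-methoxybut-2-en-1-ylidene]chromium | COC(/C=C/C)=[Cr](=C=O)(=C=O)(=C=O)(=C=O)=C=O
A3 | alternative 1 | (4E,8E,12E,14R)-14-[tert-butyl(dimethyl)silyl]oxy-13-({[tert-butyl(dimethyl)silyl]oxy}methyl)-5,9,17-trimethyloctadeca-4,8,12,16-tetraen-1-yne | CC(C)=CC[C@@H](O[Si](C)(C)C(C)(C)C)/C(=C/CC/C(C)=C/CC/C(C)=C/CC#C)CO[Si](C)(C)C(C)(C)C
A4 | alternative 2 | 1-[(2E,6E,10E,12R)-12-[tert-butyl(dimethyl)silyl]oxy-11-({[tert-butyl(dimethyl)silyl]oxy}methyl)-3,7,15-trimethylhexadeca-2,6,10,14-tetraen-1-yl]-2,5-dimethoxy-3-methylbenzene | CC(C)=CC[C@@H](O[Si](C)(C)C(C)(C)C)/C(=C/CC/C(C)=C/CC/C(C)=C/Cc1cc(OC)cc(C)c1OC)CO[Si](C)(C)C(C)(C)C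
A5 | alternative 2 | (5E,9E,11R)-11-[tert-butyl(dimethyl)silyl]oxy-10-({[tert-butyl(dimethyl)silyl]oxy}methyl)-6,14-dimethylpentadeca-5,9,13-trien-1-yne | CC(C)=CC[C@@H](O[Si](C)(C)C(C)(C)C)/C(=C/CC/C(C)=C/CCC#C)CO[Si](C)(C)C(C)(C)C
A6 | alternative 2 | 1-(chloromethyl)-2,5-dimethoxy-3-methylbenzene | ClCc1cc(OC)cc(C)c1OC
A7 | alternative 3 | (5R,6E,10E,14E)-6-({[tert-butyl(dimethyl)silyl]oxy}methyl)-16-(2,5-dimethoxy-3-methylphenyl)-2,10,14-trimethylhexadeca-2,6,10,14-tetraen-5-ol | CC(C)=CC[C@@H](O)/C(=C/CC/C(C)=C/CC/C(C)=C/Cc1cc(OC)cc(C)c1OC)CO[Si](C)(C)C(C)(C)C
A8 | alternative 3 | (2E,6E,10E)-2-({[tert-butyl(dimethyl)silyl]oxy}methyl)-12-(2,5-dimethoxy-3-methylphenyl)-6,10-dimethyldodeca-2,6,10-trienal | O=C/C(=C/CC/C(C)=C/CC/C(C)=C/Cc1cc(OC)cc(C)c1OC)CO[Si](C)(C)C(C)(C)C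
A9 | alternative 3 | 5-methyl-1-(2-methylbut-3-en-2-yl)-2-(propan-2-yl)cyclohexan-1-ol (hydroxyl cis to isopropyl, trans to methyl; one enantiomer, stereochemistry not shown here or in its parent ketone A10) | CC1CCC(C(C)C)C(O)(C(C)(C)C=C)C1
A10 | alternative 3 | trans-5-methyl-2-(propan-2-yl)cyclohexan-1-one | CC1CCC(C(=O)C1)C(C)C
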